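Core numbering: C1 (quaternary, CH3), C2 and C3 (CH2), C4 (isopropyl carbinol), C5 (ring-fusion CH), C6 (aroyloxy CH), C7 (CH2), C8 (methyl-bearing alkene C), C9 (alkene CH), C10 (isovaleryloxy CH). β is the face of the C1 methyl. The target, (1R,4S,5S,6R,10S), has C5–H and C4–OH β and the isopropyl group and both acyloxy groups α, so it is a cis-fused hydroazulene.
Retrosynthetic cuts, in order: the two ester C–O bonds; C8–CH3 back to an ester; the C4–O/C5–H pair back to a C4=C5 enone; the C4–isopropyl bond; last, C7–C8 and C1–C10 of the seven-membered ring.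
Enabling feature: in the seven-membered ring a lone methylene, C7, separates the oxygen-bearing C6 from the alkene carbon C8. Tying C6 to C8 turns C6–C7–C8 into a three-membered ring that carries the C5=C1 bond of the five-membered ring and a C9=C10 bond as cis neighbours. A [3,3] shift converts this array into the C1–C10 bond, C5=C6 and C8=C9.
Forward order: the five-membered ring is bought as a cyclopentenone and the ethoxyvinyl arm (C6, C7) is coupled on. C8–C10 arrive as a siloxy vinyldiazoacetate, and one rhodium-catalysed step closes the seven-membered ring. Isopropyl, oxygen and hydrogen follow, and the esters go on last.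
Stereochemistry: C1 and C10 come from the chiral dirhodium catalyst, relayed through the boat Cope transition state and the E enol ether. C4, C5 and C6 come from attack of oxidant, proton and hydride on the β face, because the α face is covered by C10 with its siloxy group and later by the isopropyl group.

Key step: step 5

Assumption: the sense of induction of Rh2(R-DOSP)4 (DOSP = N-(4-dodecylphenylsulfonyl)prolinate) is taken from its cyclopropanations of styrenes and dienes (carbene carbon, substituted alkene carbon, CH2 run clockwise when seen from the face bearing the donor group); Rh2(S-DOSP)4 would be used in the same way if the opposite sense were found.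

Step 1
Reactants: 1 3-methylcyclopent-2-en-1-one
Product: 2 2-iodo-3-methylcyclopent-2-en-1-one
Conditions: I2, pyridine, CH2Cl2, 0 °C → rt
Reagents that add atoms: iodine, [I][I]
Why: Pyridine-mediated α-iodination of an enone (conjugate addition of pyridine, iodination of the enolate, elimination) should place iodine on the only vinylic CH, the future C5, and creates no stereocentre.

Step 2
Reactants: 2 2-iodo-3-methylcyclopent-2-en-1-one; 3 tributyl(1-ethoxyvinyl)stannane
Product: 4 2-(1-ethoxyvinyl)-3-methylcyclopent-2-en-1-one
Conditions: Pd2(dba)3 (cat.), AsPh3, CuI, NMP, rt → 50 °C; Et3N-washed silica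
Reagents that add atoms: none
Why: Stille coupling of an α-iodoenone with an α-alkoxyvinylstannane forms C5–C6, and the AsPh3/CuI acceleration keeps the temperature low enough to spare the acid- and heat-sensitive 2-alkoxydiene.

Step 3
Reactants: 5 ethyl diazoacetate; 6 (tert-butyldimethylsilyloxy)acetaldehyde
Product: 7 ethyl 4-(tert-butyldimethylsilyloxy)-2-diazo-3-hydroxybutanoate (racemic)
Conditions: DBU (cat.), MeCN, rt
Reagents that add atoms: none
Why: The base-catalysed aldol-type addition of a diazoacetate to an aldehyde is a standard route to β-hydroxy-α-diazo esters, it forms C8–C9, and its racemic carbinol centre is erased in step 4.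

Step 4
Reactants: 7 ethyl 4-(tert-butyldimethylsilyloxy)-2-diazo-3-hydroxybutanoate
Product: 9 ethyl (E)-4-(tert-butyldimethylsilyloxy)-2-diazobut-3-enoate, via phosphorodichloridate ester 8 (not isolated)
Conditions: POCl3, Et3N, CH2Cl2, 0 °C → rt; used at once
Reagents that add atoms: phosphoryl chloride, O=P(Cl)(Cl)Cl (its atoms stay in 8 only)
Why: Dehydration of a β-hydroxy-α-diazo ester through an activated phosphate ester is the usual entry to vinyldiazoacetates, only C10 carries removable hydrogens, and the E enol ether should prevail because it keeps the siloxy group away from the diazo ester.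

Step 5
Reactants: 4 2-(1-ethoxyvinyl)-3-methylcyclopent-2-en-1-one; 9 ethyl (E)-4-(tert-butyldimethylsilyloxy)-2-diazobut-3-enoate
Product: 11 ethyl (8S,8aR)-8-(tert-butyldimethylsilyloxy)-4-ethoxy-8a-methyl-3-oxo-1,2,3,5,8,8a-hexahydroazulene-6-carboxylate, via cis-dialkenylcyclopropane 10 (not isolated)
Conditions: Rh2(R-DOSP)4 (1 mol %), hexanes/PhCF3, −20 °C → rt, 9 added slowly; then 70 °C
Reagents that add atoms: none
Why: Rh2(R-DOSP)4 expels N2 from 9 to give a donor–acceptor dirhodium vinylcarbene (carbene carbon C8, arm C9=C10) that adds in a concerted but asynchronous [2+1] fashion across C6=C7 of 4, and the cis-dialkenylcyclopropane 10 then undergoes a Cope rearrangement that breaks C6–C8 and joins C1 to C10, the closest known reaction type being the tandem cyclopropanation/Cope formal (4+3) cycloaddition of vinyldiazoacetates with 1,3-dienes, which tolerates 2-oxygenated dienes and fully substituted diene termini. The three-membered ring closes by carbene transfer and the seven-membered ring by the [3,3]-sigmatropic shift through the boat transition state that a cis-dialkenylcyclopropane has to adopt, pulled along by loss of ring strain, by the push–pull character of the C6(OEt)–C8(CO2Et) bond and by the vinylogous ester that emerges. The prolinate ligands choose the carbene face that is attacked and so fix C6 and C8 of 10, and the suprafacial shift passes this information on to C1 and C10. Within the boat the E-siloxy group on C10 and C2 on C1 point outward while the C1 methyl (cis to C6 across C1=C5) points inward, so the C10 oxygen ends cis to C2 and trans to the methyl group. The step needs attack at C6=C7 and not at C1=C5, which the terminal, 1,1-disubstituted, ethoxy-activated nature of the former and the tetrasubstituted, carbonyl-deactivated nature of the latter secure, and it needs bond formation at C8 and not at C10 of the carbene, which the substituted terminus, the small ester and the hydrocarbon medium favour. It also needs the two alkenyl groups cis, the usual outcome since the larger alkene substituent settles next to the vinyl donor and away from the ester, and any trans isomer should drain into the same product on warming through reversible opening of the donor–acceptor bond.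

Step 6
Reactants: 11 hydroazulenone from step 5; 12 isopropylmagnesium chloride
Product: 14 ethyl (8S,8aR)-8-(tert-butyldimethylsilyloxy)-3-isopropyl-8a-methyl-4-oxo-1,2,4,5,8,8a-hexahydroazulene-6-carboxylate (C4=C5 enone with C6 ketone), via tertiary carbinol 13 (not isolated)
Conditions: CeCl3, THF, −78 °C; then 1 M HCl, 0 °C
Reagents that add atoms: water, O (C6 carbonyl oxygen after ionisation of the C4 hydroxyl)
Why: The weakly basic organocerium reagent adds 1,2 to the vinylogous ester carbonyl faster than to the hindered conjugated ester at −78 °C, and the acid-induced Stork–Danheiser transposition then moves the carbonyl to C6 and gives the C4=C5 enone, so the C4 configuration of 13 is of no consequence.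

Step 7
Reactants: 14 C4=C5 enone
Product: 15 4β,5β-epoxy-6-ketone (C8 ethyl ester, C8=C9, C10 α-OTBS, C1 β-CH3)
Conditions: dimethyldioxirane, acetone/CH2Cl2, 0 °C → rt
Reagents that add atoms: dimethyldioxirane, CC1(C)OO1
Why: Neutral electrophilic dioxirane epoxidation of an enone avoids base at the acidic C7 methylene, should prefer the tetrasubstituted C4=C5 bond (twisted out of conjugation by the clash of the isopropyl group with the C6 carbonyl) over the ester-bearing C8=C9 bond, and should deliver oxygen to the β face because C10 and its siloxy group, cis to C2, cover the α face, which sets C4.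

Step 8
Reactants: 15 4β,5β-epoxy-6-ketone
Product: 16 β-hydroxy ketone with C4 β-OH, C4 α-isopropyl, C5 β-H (cis-fused), C6 ketone, C8 ethyl ester, C10 α-OTBS
Conditions: SmI2, THF/MeOH, −90 °C; pH 7 buffer
Reagents that add atoms: none
Why: Reductive cleavage of an α,β-epoxy ketone by SmI2 (two single-electron transfers, scission of the C5–O bond next to the ketyl) leaves the C4–O bond untouched and gives a trivalent samarium enolate that methanol should protonate at C5 from the β face, which carries only the C1 methyl and the metal-bound C4 oxygen while the α face carries the isopropyl group and C10, so the cis fusion is the kinetic outcome and 16 is reduced without storage.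

Step 9
Reactants: 16 β-hydroxy ketone
Product: 17 triol with C4 β-OH, C6 α-OH, C8 CH2OH, C10 α-OTBS
Conditions: i-Bu2AlH (excess), CH2Cl2, −78 → −40 °C; aq. potassium sodium tartrate
Reagents that add atoms: none
Why: i-Bu2AlH reduces the ketone and, by 1,2-reduction, the conjugated ester in one operation, and under steric approach control hydride should reach C6 from the convex β face, on the side of C5–H and anti to the fully substituted C4, which places the C6 hydroxyl α.

Step 10
Reactants: 17 triol
Product: 19 4β,6α-diol bearing the C8 methyl group (C10 α-OTBS), via allylic sulfate 18 (not isolated)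
Conditions: SO3·pyridine (1.2 equiv), THF, 0 °C; then LiAlH4, 0 °C → rt
Reagents that add atoms: sulfur trioxide–pyridine, O=S(=O)=O.c1ccncc1 (its atoms stay in 18 only)
Why: In this allylic deoxygenation through a sulfate monoester the unhindered primary allylic hydroxyl is sulfated first and hydride displaces the sulfate by direct SN2 attack at the CH2, so C8=C9 stays in place and no stereocentre is touched.

Step 11
Reactants: 19 4β,6α-diol; 20 4-acetoxybenzoyl chloride
Product: 21 C6 α-(4-acetoxybenzoate) of 19
Conditions: DMAP, Et3N, CH2Cl2, rt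
Reagents that add atoms: none
Why: In this DMAP-catalysed acylation only the secondary C6 hydroxyl can react, since the C4 hydroxyl is tertiary and C10 is silylated, and the C6–O bond is not broken.

Step 12
Reactants: 21 C6 α-(4-acetoxybenzoate)
Product: 22 C10 α-alcohol (C4 β-OH, C6 α-(4-acetoxybenzoate))
Conditions: HF·pyridine, pyridine, THF, 0 °C → rt
Reagents that add atoms: none
Why: Fluoride-driven cleavage of the silyl ether in a weakly acidic medium leaves the aryl acetate, the benzoate and the tertiary alcohol alone.

Step 13
Reactants: 22 C10 α-alcohol; 23 3-methylbutanoyl chloride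
Product: 24 C10 α-(3-methylbutanoate) of 22
Conditions: DMAP, Et3N, CH2Cl2, rt
Reagents that add atoms: none
Why: DMAP-catalysed acylation takes the only secondary hydroxyl left, the allylic one at C10, with retention, while the tertiary C4 hydroxyl stays free.

Step 14
Reactants: 24 diester aryl acetate
Product: 25 target, (3S,3aS,4R,8S,8aR)-3-hydroxy-3-isopropyl-6,8a-dimethyl-8-(3-methylbutanoyloxy)-1,2,3,3a,4,5,8,8a-octahydroazulen-4-yl 4-hydroxybenzoate
Conditions: pyrrolidine, CH2Cl2, 0 °C
Reagents that add atoms: none
Why: Aminolysis singles out the aryl acetate, whose leaving group is a phenoxide stabilised by the para ester, while the hindered alkyl 3-methylbutanoate and the benzoate react far more slowly.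

Compound list
1 | 3-methylcyclopent-2-en-1-one | CC1=CC(=O)CC1 | starting material
2 | 2-iodo-3-methylcyclopent-2-en-1-one | CC1=C(I)C(=O)CC1 | intermediate
3 | tributyl(1-ethoxyvinyl)stannane | CCOC(=C)[Sn](CCCC)(CCCC)CCCC | starting material
4 | 2-(1-ethoxyvinyl)-3-methylcyclopent-2-en-1-one | CCOC(=C)C1=C(C)CCC1=O | intermediate
5 | ethyl diazoacetate | CCOC(=O)C=[N+]=[N-] | starting material
6 | (tert-butyldimethylsilyloxy)acetaldehyde | CC(C)(C)[Si](C)(C)OCC=O | starting material
7 | ethyl 4-(tert-butyldimethylsilyloxy)-2-diazo-3-hydroxybutanoate, racemic | CCOC(=O)C(=[N+]=[N-])C(O)CO[Si](C)(C)C(C)(C)C | intermediate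
8 | phosphorodichloridate ester of 7, racemic, not isolated | CCOC(=O)C(=[N+]=[N-])C(CO[Si](C)(C)C(C)(C)C)OP(=O)(Cl)Cl | intermediate
9 | ethyl (E)-4-(tert-butyldimethylsilyloxy)-2-diazobut-3-enoate | CCOC(=O)C(=[N+]=[N-])/C=C/O[Si](C)(C)C(C)(C)C | intermediate
10 | ethyl (1R,2S)-1-[(E)-2-(tert-butyldimethylsilyloxy)vinyl]-2-ethoxy-2-(2-methyl-5-oxocyclopent-1-en-1-yl)cyclopropane-1-carboxylate, alkenyl arms cis, not isolated | CCOC(=O)[C@@]1(/C=C/O[Si](C)(C)C(C)(C)C)C[C@]1(OCC)C2=C(C)CCC2=O | intermediate
11 | ethyl (8S,8aR)-8-(tert-butyldimethylsilyloxy)-4-ethoxy-8a-methyl-3-oxo-1,2,3,5,8,8a-hexahydroazulene-6-carboxylate (C1 β-CH3, C10 α-OTBS, C4 ketone, C5=C6 enol ether, C8 ester) | CCOC(=O)C1=C[C@H](O[Si](C)(C)C(C)(C)C)[C@]2(C)CCC(=O)C2=C(OCC)C1 | intermediate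
12 | isopropylmagnesium chloride | CC(C)[Mg]Cl | starting material
13 | tertiary carbinol from 11, drawn as the 4α-hydroxy-4β-isopropyl epimer expected from β-face attack, C5=C6 enol ether kept, not isolated | CCOC(=O)C1=C[C@H](O[Si](C)(C)C(C)(C)C)[C@]2(C)CC[C@@](O)(C(C)C)C2=C(OCC)C1 | intermediate
14 | ethyl (8S,8aR)-8-(tert-butyldimethylsilyloxy)-3-isopropyl-8a-methyl-4-oxo-1,2,4,5,8,8a-hexahydroazulene-6-carboxylate (C4=C5 enone, C6 ketone) | CCOC(=O)C1=C[C@H](O[Si](C)(C)C(C)(C)C)[C@]2(C)CCC(C(C)C)=C2C(=O)C1 | intermediate
15 | 4β,5β-epoxide of 14 | CCOC(=O)C1=C[C@H](O[Si](C)(C)C(C)(C)C)[C@]2(C)CC[C@@]3(C(C)C)O[C@@]23C(=O)C1 | intermediate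
16 | β-hydroxy ketone: C4 β-OH, C4 α-isopropyl, C5 β-H, C6 ketone, C8 ethyl ester, C10 α-OTBS | CCOC(=O)C1=C[C@H](O[Si](C)(C)C(C)(C)C)[C@]2(C)CC[C@](O)(C(C)C)[C@@H]2C(=O)C1 | intermediate
17 | triol: C4 β-OH, C6 α-OH, C8 CH2OH, C10 α-OTBS | OCC1=C[C@H](O[Si](C)(C)C(C)(C)C)[C@]2(C)CC[C@](O)(C(C)C)[C@@H]2[C@H](O)C1 | intermediate
18 | hydrogen sulfate of the C8 CH2OH group of 17, not isolated | OS(=O)(=O)OCC1=C[C@H](O[Si](C)(C)C(C)(C)C)[C@]2(C)CC[C@](O)(C(C)C)[C@@H]2[C@H](O)C1 | intermediate
19 | diol: C4 β-OH, C6 α-OH, C8 CH3, C10 α-OTBS | CC1=C[C@H](O[Si](C)(C)C(C)(C)C)[C@]2(C)CC[C@](O)(C(C)C)[C@@H]2[C@H](O)C1 | intermediate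
20 | 4-acetoxybenzoyl chloride | CC(=O)Oc1ccc(cc1)C(=O)Cl | starting material
21 | C6 α-(4-acetoxybenzoate) of 19 | CC1=C[C@H](O[Si](C)(C)C(C)(C)C)[C@]2(C)CC[C@](O)(C(C)C)[C@@H]2[C@H](OC(=O)c2ccc(OC(C)=O)cc2)C1 | intermediate
22 | C10 α-alcohol from 21 | CC1=C[C@H](O)[C@]2(C)CC[C@](O)(C(C)C)[C@@H]2[C@H](OC(=O)c2ccc(OC(C)=O)cc2)C1 | intermediate
23 | 3-methylbutanoyl chloride (isovaleryl chloride) | CC(C)CC(=O)Cl | starting material
24 | C10 α-(3-methylbutanoate) of 22 | CC1=C[C@H](OC(=O)CC(C)C)[C@]2(C)CC[C@](O)(C(C)C)[C@@H]2[C@H](OC(=O)c2ccc(OC(C)=O)cc2)C1 | intermediate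
25 | target, (1R,4S,5S,6R,10S) in core numbering | CC1=C[C@H](OC(=O)CC(C)C)[C@]2(C)CC[C@](O)(C(C)C)[C@@H]2[C@H](OC(=O)c2ccc(O)cc2)C1 | target

Total step count: 14. Longest linear sequence: 12 (steps 1, 2 and 5 to 14).

Steps most likely to fail

Step 5. The carbene from 9 is a strong push–pull system, and several processes could erode the (4+3) pathway:
- attack of the enol ether of 4 at the oxygen-bearing terminus C10 instead of at C8;
- capture of the carbene by the enol ether of a second molecule of 9;
- closure of 9 to a pyrazole before it meets the catalyst;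
- formation of the trans-dialkenylcyclopropane followed by collapse to a cyclopentene.

The fallback lowers the donor strength at C10 by changing from an enol silane to a sturdier enol ester, and restores the silyl ether afterwards. It sets out from 5 and comes back at 11. DBU-catalysed addition of 5 to 2-oxoethyl acetate would give ethyl 4-acetoxy-2-diazo-3-hydroxybutanoate F1. POCl3/Et3N would dehydrate it through the phosphorodichloridate F2 to ethyl (E)-4-acetoxy-2-diazobut-3-enoate F3. Decomposition of F3 by Rh2(R-DOSP)4 in the presence of 4 would lead through the cis-dialkenylcyclopropane F4 to the C10 α-acetate F5. K2CO3 in ethanol at 0 °C would free the C10 alcohol F6, and TBSOTf/2,6-lutidine would give 11.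

Step 7. The concerns are slow oxygen transfer to the hindered and still deactivated tetrasubstituted alkene, competing attack at C8=C9, and poor facial selectivity. The fallback takes the carbonyl away during the epoxidation, so that C4=C5 becomes an ordinary electron-rich alkene flanked by two α-siloxy groups. It sets out from 14 and comes back at 15. Luche reduction (NaBH4, CeCl3·7H2O, MeOH, −40 °C, hydride from the β face) would give the 6α-allylic alcohol F7, and TESOTf/2,6-lutidine its triethylsilyl ether F8. m-CPBA/NaHCO3 would give the 4β,5β-epoxide F9 by attack opposite to both siloxy groups. Pyridine-buffered HF·pyridine at 0 °C would remove the more labile triethylsilyl group to give the epoxy alcohol F10, and Dess–Martin periodinane would return 15.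

Step 8. The cis-fused product could be lost through protonation of the enolate from the α face, epimerisation of C5 toward the trans-fused isomer, or β-elimination back to 14. The fallback sets C5–H by a stereospecific syn addition instead of an enolate protonation. It sets out from 15 and comes back at 16. Wharton transposition (N2H4·H2O, AcOH, MeOH) would pass through the epoxy hydrazone F11 to the allylic alcohol F12, which keeps the C4 β-hydroxyl and has a C5=C6 bond. BH3·THF should add hydrogen to C5 and boron to C6 from the β face, the face of the C4 oxygen and opposite to the isopropyl group and C10, to give the borane F13. NaBO3·4H2O would turn F13 into the 4β,6β-diol F14. Dess–Martin periodinane, which oxidises only the secondary alcohol and needs no base, would give 16 for immediate reduction in step 9.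

Further compounds
F1 | step 5 | ethyl 4-acetoxy-2-diazo-3-hydroxybutanoate, racemic | CCOC(=O)C(=[N+]=[N-])C(O)COC(C)=O
F2 | step 5 | phosphorodichloridate ester of F1, racemic | CCOC(=O)C(=[N+]=[N-])C(COC(C)=O)OP(=O)(Cl)Cl
F3 | step 5 | ethyl (E)-4-acetoxy-2-diazobut-3-enoate | CCOC(=O)C(=[N+]=[N-])/C=C/OC(C)=O
F4 | step 5 | acetoxyvinyl analogue of cyclopropane 10, alkenyl arms cis | CCOC(=O)[C@@]1(/C=C/OC(C)=O)C[C@]1(OCC)C2=C(C)CCC2=O
F5 | step 5 | C10 α-acetate analogue of 11 | CCOC(=O)C1=C[C@H](OC(C)=O)[C@]2(C)CCC(=O)C2=C(OCC)C1
F6 | step 5 | C10 α-alcohol analogue of 11 | CCOC(=O)C1=C[C@H](O)[C@]2(C)CCC(=O)C2=C(OCC)C1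
F7 | step 7 | 6α-allylic alcohol from 14 | CCOC(=O)C1=C[C@H](O[Si](C)(C)C(C)(C)C)[C@]2(C)CCC(C(C)C)=C2[C@H](O)C1
F8 | step 7 | 6α-triethylsilyl ether of F7 | CCOC(=O)C1=C[C@H](O[Si](C)(C)C(C)(C)C)[C@]2(C)CCC(C(C)C)=C2[C@H](O[Si](CC)(CC)CC)C1
F9 | step 7 | 4β,5β-epoxide of F8 | CCOC(=O)C1=C[C@H](O[Si](C)(C)C(C)(C)C)[C@]2(C)CC[C@@]3(C(C)C)O[C@@]23[C@H](O[Si](CC)(CC)CC)C1
F10 | step 7 | 4β,5β-epoxy-6α-alcohol | CCOC(=O)C1=C[C@H](O[Si](C)(C)C(C)(C)C)[C@]2(C)CC[C@@]3(C(C)C)O[C@@]23[C@H](O)C1
F11 | step 8 | hydrazone of 15 | CCOC(=O)C1=C[C@H](O[Si](C)(C)C(C)(C)C)[C@]2(C)CC[C@@]3(C(C)C)O[C@@]23C(=NN)C1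
F12 | step 8 | allylic alcohol with C4 β-OH and C5=C6 | CCOC(=O)C1=C[C@H](O[Si](C)(C)C(C)(C)C)[C@]2(C)CC[C@](O)(C(C)C)C2=CC1
F13 | step 8 | C6 β-borane with C5 β-H, drawn as the dihydroborane | CCOC(=O)C1=C[C@H](O[Si](C)(C)C(C)(C)C)[C@]2(C)CC[C@](O)(C(C)C)[C@@H]2[C@@H](B)C1
F14 | step 8 | 4β,6β-diol with C5 β-H | CCOC(=O)C1=C[C@H](O[Si](C)(C)C(C)(C)C)[C@]2(C)CC[C@](O)(C(C)C)[C@@H]2[C@@H](O)C1
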